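## Retrosynthetic overview

1. The target comes from a 6-alkenyl salicylaldehyde by acetonide hydrolysis and aldehyde reduction.
2. Key disconnection: the aryl–alkenyl bond (ortho to the butanediol chain, meta to the phenol OH). It is made in one electrochemical operation: anodic dearomatisation of a 5-alkyl salicylaldehyde to a spirodienone, alkenyl transfer from boron to the doubly activated ring carbon, then rearomatisation.
3. The salicylaldehyde comes from L-tyrosine, which supplies the benzene ring, the phenol oxygen and the (S) carbinol (diazotisation with retention, esterification, MeMgBr, ortho-formylation).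
4. The (E)-alkenyl trifluoroborate comes from L-tartrate (both diol centres): divinyl dioxolane, then two cross-metatheses (vinylboronate, hept-1-ene).
5. Rings: no ring of the target is built, since the benzene ring is bought. An oxolane spiro ring forms and reopens inside the key step, and the bought dioxolane ring is opened in step 9.

Assumption: the SMILES is read as (1E,3S,4S,5E) in the undecadienediol chain and (2S) in the butanediol chain; L-tyrosine, dimethyl 2,3-O-isopropylidene-L-tartrate, vinylboronic acid pinacol ester and hept-1-ene are taken as commercial.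

## Route

Step 1
Reactants: 1 L-tyrosine
Product: 2 (2S)-2-hydroxy-3-(4-hydroxyphenyl)propanoic acid
Conditions: NaNO2, 1 M H2SO4 (aq), 0 °C → rt
Reagents that add atoms: water (O)
Why: Diazotisation of the α-amino acid with neighbouring-group participation of the carboxylate; two successive inversions give net retention, so the (S) centre of 1 becomes the (S) carbinol of 2.

Step 2
Reactants: 2 (2S)-2-hydroxy-3-(4-hydroxyphenyl)propanoic acid
Product: 3 methyl (2S)-2-hydroxy-3-(4-hydroxyphenyl)propanoate
Conditions: MeOH, H2SO4 (cat.), reflux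
Reagents that add atoms: methanol (CO)
Why: Fischer esterification; the phenol and the secondary alcohol are not esterified and the stereocentre is not touched.

Step 3
Reactants: 3 methyl (2S)-2-hydroxy-3-(4-hydroxyphenyl)propanoate
Product: 4 4-[(2S)-2,3-dihydroxy-3-methylbutyl]phenol
Conditions: MeMgBr (5 equiv), THF, 0 °C → rt; aq. NH4Cl
Reagents that add atoms: methylmagnesium bromide (C[Mg]Br)
Why: Double Grignard addition to the ester (two further equivalents are spent on the phenol and the hydroxyl group); the carbinol centre sits as its alkoxide and is not epimerised.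

Step 4
Reactants: 4 4-[(2S)-2,3-dihydroxy-3-methylbutyl]phenol
Product: 6 5-[(2S)-2,3-dihydroxy-3-methylbutyl]-2-hydroxybenzaldehyde, via hydroxymethyl phenol 5 (not isolated)
Conditions: MgCl2, Et3N, (CH2O)n, MeCN, reflux; 1 M HCl work-up
Reagents that add atoms: paraformaldehyde, as formaldehyde (C=O)
Why: Casnati–Skattebøl ortho-formylation: the ArOMgCl phenoxide delivers formaldehyde to the ortho carbon (both ortho positions are equivalent, para is blocked) to give 5, whose benzylic alkoxide passes hydride to a second formaldehyde; the aliphatic hydroxyls are not ionised by Et3N and the stereocentre is untouched.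

Step 5
Reactants: 7 dimethyl (4R,5R)-2,2-dimethyl-1,3-dioxolane-4,5-dicarboxylate
Product: 9 (4S,5S)-4,5-diethenyl-2,2-dimethyl-1,3-dioxolane, via dialdehyde 8 (not isolated)
Conditions: iBu2AlH (2.05 equiv), toluene, −78 °C; then Ph3PCH3Br/KN(SiMe3)2, THF, −78 °C → rt
Reagents that add atoms: methyltriphenylphosphonium bromide (C[P+](c1ccccc1)(c1ccccc1)c1ccccc1.[Br-])
Why: Partial ester reduction stops at the R–CH(OMe)–OAl(iBu)2 stage at −78 °C and Wittig methylenation in the same flask avoids handling the epimerisable dialdehyde 8; both centres are kept (trans ring), and the descriptors change from R to S only because vinyl ranks below the ring carbon where the ester ranked above it.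

Step 6
Reactants: 9 (4S,5S)-4,5-diethenyl-2,2-dimethyl-1,3-dioxolane, 10 2-ethenyl-4,4,5,5-tetramethyl-1,3,2-dioxaborolane
Product: 11 2-[(E)-2-[(4S,5S)-5-ethenyl-2,2-dimethyl-1,3-dioxolan-4-yl]ethenyl]-4,4,5,5-tetramethyl-1,3,2-dioxaborolane
Conditions: 9 (3 equiv), second-generation Hoveyda–Grubbs catalyst RuCl2(H2IMes)(=CH-C6H4-2-OiPr) (2 mol%), CH2Cl2, 40 °C
Reagents that add atoms: none
Why: Olefin cross-metathesis; the threefold excess of C2-symmetric 9 makes the mono-coupled product dominant and vinylboronates give the (E)-alkenylboronate selectively; the allylic stereocentres are not involved.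

Step 7
Reactants: 11 2-[(E)-2-[(4S,5S)-5-ethenyl-2,2-dimethyl-1,3-dioxolan-4-yl]ethenyl]-4,4,5,5-tetramethyl-1,3,2-dioxaborolane, 12 hept-1-ene
Product: 14 potassium trifluoro[(E)-2-[(4S,5S)-5-[(1E)-hept-1-en-1-yl]-2,2-dimethyl-1,3-dioxolan-4-yl]ethenyl]borate, via pinacol boronate 13 (not isolated)
Conditions: 12 (5 equiv), second-generation Hoveyda–Grubbs catalyst RuCl2(H2IMes)(=CH-C6H4-2-OiPr) (3 mol%), CH2Cl2, 40 °C; then KHF2, MeOH/H2O, rt; recrystallise (acetone/Et2O)
Reagents that add atoms: potassium hydrogen difluoride (F[H-]F.[K+])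
Why: Second olefin cross-metathesis at the remaining terminal vinyl group (the 1,2-disubstituted alkenylboronate is a poor metathesis partner), E-selective under thermodynamic control helped by the allylic branching; KHF2 then turns pinacol boronate 13 into the crystalline trifluoroborate, and recrystallisation removes residual Z isomer and ruthenium.

Step 8
Reactants: 6 5-[(2S)-2,3-dihydroxy-3-methylbutyl]-2-hydroxybenzaldehyde, 14 potassium trifluoro[(E)-2-[(4S,5S)-5-[(1E)-hept-1-en-1-yl]-2,2-dimethyl-1,3-dioxolan-4-yl]ethenyl]borate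
Product: 18 3-[(2S)-2,3-dihydroxy-3-methylbutyl]-2-[(E)-2-[(4S,5S)-5-[(1E)-hept-1-en-1-yl]-2,2-dimethyl-1,3-dioxolan-4-yl]ethenyl]-6-hydroxybenzaldehyde, via spirodienone 15 (not isolated), via alkenyldifluoroborane 16 (not isolated), via conjugate adduct 17 (not isolated)
Conditions: divided cell, graphite anode, Pt cathode, 5 mA cm−2, 2.1 F mol−1, 14 (1.3 equiv), 2,6-lutidine, nBu4NBF4, MeCN/(CF3)2CHOH (4:1), 0 °C; then current off, 40 °C; aq. NaHCO3
Reagents that add atoms: none
Why: Proposed new method: anodic two-electron oxidation of the para-alkyl phenol 6 gives a phenoxonium ion that is trapped at the para carbon by the tertiary hydroxyl (five-membered ring), so spirodienone 15 forms without an external nucleophile; its C6=C7 bond is activated by both the ring ketone and the formyl group, and the formyl oxygen, s-cis to that bond, binds the tricoordinate boron of 16 (freed from 14 by loss of fluoride to the (CF3)2CHOH/lutidinium medium), so the alkenyl group moves from boron to C6 through a six-membered chair transition state with retention of the E geometry; adduct 17 rearomatises by expelling the tertiary alkoxide, which restores the diol side chain and erases the spiro and ring sp3 centres, so no new stereocentre survives and the three existing ones are untouched; closest known reaction types are the oxidative (anodic or PhI(OAc)2) spirocyclisation of tyrosine-type phenols, the 1,4-addition of alkenylboranes and alkenyldifluoroboranes to cisoid enones, and conjugate addition/rearomatisation of quinol ethers as a formal meta-functionalisation of phenols.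

Step 9
Reactants: 18 3-[(2S)-2,3-dihydroxy-3-methylbutyl]-2-[(E)-2-[(4S,5S)-5-[(1E)-hept-1-en-1-yl]-2,2-dimethyl-1,3-dioxolan-4-yl]ethenyl]-6-hydroxybenzaldehyde
Product: 19 3-[(2S)-2,3-dihydroxy-3-methylbutyl]-2-[(1E,3S,4S,5E)-3,4-dihydroxyundeca-1,5-dien-1-yl]-6-hydroxybenzaldehyde
Conditions: AcOH/H2O/THF (3:1:1), 50 °C
Reagents that add atoms: none
Why: Acid-catalysed acetal hydrolysis, done at the aldehyde stage where the electron-poor ring disfavours ionisation of the styryl carbinol, so the three carbinol centres keep their configuration.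

Step 10
Reactants: 19 3-[(2S)-2,3-dihydroxy-3-methylbutyl]-2-[(1E,3S,4S,5E)-3,4-dihydroxyundeca-1,5-dien-1-yl]-6-hydroxybenzaldehyde
Product: 20 (1E,3S,4S,5E)-1-[6-[(2S)-2,3-dihydroxy-3-methylbutyl]-3-hydroxy-2-(hydroxymethyl)phenyl]undeca-1,5-diene-3,4-diol
Conditions: NaBH4, MeOH, 0 °C
Reagents that add atoms: none
Why: Chemoselective borohydride reduction of the aryl aldehyde at 0 °C; alkenes and carbinol centres are unaffected.

## Compound list

1 | L-tyrosine | N[C@@H](Cc1ccc(O)cc1)C(=O)O | starting material
2 | (2S)-2-hydroxy-3-(4-hydroxyphenyl)propanoic acid | Oc1ccc(C[C@H](O)C(=O)O)cc1 | intermediate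
3 | methyl (2S)-2-hydroxy-3-(4-hydroxyphenyl)propanoate | Oc1ccc(C[C@H](O)C(=O)OC)cc1 | intermediate
4 | 4-[(2S)-2,3-dihydroxy-3-methylbutyl]phenol | Oc1ccc(C[C@H](O)C(C)(C)O)cc1 | intermediate
5 | 4-[(2S)-2,3-dihydroxy-3-methylbutyl]-2-(hydroxymethyl)phenol (present as its magnesium alkoxide) | OCc1cc(C[C@H](O)C(C)(C)O)ccc1O | intermediate (not isolated)
6 | 5-[(2S)-2,3-dihydroxy-3-methylbutyl]-2-hydroxybenzaldehyde | O=Cc1cc(C[C@H](O)C(C)(C)O)ccc1O | intermediate
7 | dimethyl (4R,5R)-2,2-dimethyl-1,3-dioxolane-4,5-dicarboxylate | COC(=O)[C@@H]1OC(C)(C)O[C@H]1C(=O)OC | starting material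
8 | (4R,5R)-2,2-dimethyl-1,3-dioxolane-4,5-dicarbaldehyde (present as its aluminium hemiacetal) | O=C[C@@H]1OC(C)(C)O[C@H]1C=O | intermediate (not isolated)
9 | (4S,5S)-4,5-diethenyl-2,2-dimethyl-1,3-dioxolane | C=C[C@@H]1OC(C)(C)O[C@H]1C=C | intermediate
10 | 2-ethenyl-4,4,5,5-tetramethyl-1,3,2-dioxaborolane | C=CB1OC(C)(C)C(C)(C)O1 | starting material
11 | 2-[(E)-2-[(4S,5S)-5-ethenyl-2,2-dimethyl-1,3-dioxolan-4-yl]ethenyl]-4,4,5,5-tetramethyl-1,3,2-dioxaborolane | C=C[C@@H]1OC(C)(C)O[C@H]1/C=C/B2OC(C)(C)C(C)(C)O2 | intermediate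
12 | hept-1-ene | C=CCCCCC | starting material
13 | 2-[(E)-2-[(4S,5S)-5-[(1E)-hept-1-en-1-yl]-2,2-dimethyl-1,3-dioxolan-4-yl]ethenyl]-4,4,5,5-tetramethyl-1,3,2-dioxaborolane | CCCCC/C=C/[C@@H]1OC(C)(C)O[C@H]1/C=C/B2OC(C)(C)C(C)(C)O2 | intermediate (not isolated)
14 | potassium trifluoro[(E)-2-[(4S,5S)-5-[(1E)-hept-1-en-1-yl]-2,2-dimethyl-1,3-dioxolan-4-yl]ethenyl]borate | CCCCC/C=C/[C@@H]1OC(C)(C)O[C@H]1/C=C/[B-](F)(F)F.[K+] | intermediate
15 | (3S)-3-hydroxy-2,2-dimethyl-8-oxo-1-oxaspiro[4.5]deca-6,9-diene-7-carbaldehyde (both spiro epimers) | O=CC1=CC2(C[C@H](O)C(C)(C)O2)C=CC1=O | intermediate (not isolated)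
16 | difluoro[(E)-2-[(4S,5S)-5-[(1E)-hept-1-en-1-yl]-2,2-dimethyl-1,3-dioxolan-4-yl]ethenyl]borane | CCCCC/C=C/[C@@H]1OC(C)(C)O[C@H]1/C=C/B(F)F | intermediate (not isolated)
17 | (3S)-6-[(E)-2-[(4S,5S)-5-[(1E)-hept-1-en-1-yl]-2,2-dimethyl-1,3-dioxolan-4-yl]ethenyl]-3-hydroxy-2,2-dimethyl-8-oxo-1-oxaspiro[4.5]dec-9-ene-7-carbaldehyde (keto-aldehyde form shown; present as its boron-bound enolate, diastereomer mixture at the transient centres) | CCCCC/C=C/[C@@H]1OC(C)(C)O[C@H]1/C=C/C2C(C=O)C(=O)C=CC23C[C@H](O)C(C)(C)O3 | intermediate (not isolated)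
18 | 3-[(2S)-2,3-dihydroxy-3-methylbutyl]-2-[(E)-2-[(4S,5S)-5-[(1E)-hept-1-en-1-yl]-2,2-dimethyl-1,3-dioxolan-4-yl]ethenyl]-6-hydroxybenzaldehyde | CCCCC/C=C/[C@@H]1OC(C)(C)O[C@H]1/C=C/c2c(C[C@H](O)C(C)(C)O)ccc(O)c2C=O | intermediate
19 | 3-[(2S)-2,3-dihydroxy-3-methylbutyl]-2-[(1E,3S,4S,5E)-3,4-dihydroxyundeca-1,5-dien-1-yl]-6-hydroxybenzaldehyde | CCCCC/C=C/[C@H](O)[C@@H](O)/C=C/c1c(C[C@H](O)C(C)(C)O)ccc(O)c1C=O | intermediate
20 | (1E,3S,4S,5E)-1-[6-[(2S)-2,3-dihydroxy-3-methylbutyl]-3-hydroxy-2-(hydroxymethyl)phenyl]undeca-1,5-diene-3,4-diol | CCCCC/C=C/[C@H](O)[C@@H](O)/C=C/c1c(C[C@H](O)C(C)(C)O)ccc(O)c1CO | target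

## Step count and risks

Total: 10 steps. Longest linear sequence: 7 steps (1, 2, 3, 4, 8, 9, 10); the boron partner takes 3 steps (5 to 7) before the union.

Steps most likely to fail:

1. Step 8 (the proposed electrochemical alkenylation). The boron-to-carbon transfer may be too slow without a stronger Lewis acid, 15 may be lost to adventitious nucleophiles, or the alkenyl group may add 1,2 to the aldehyde. The fallback sets out from 6 and 14 and comes back at 18, using known chemistry only. 6 is dearomatised with PhI(OAc)2 in MeCN/(CF3)2CHOH at 0 °C and spirodienone 15 is isolated. LiBr and AcOH in MeCN then add bromide to the doubly activated C6, and the adduct aromatises at once with opening of the oxolane to give 2-bromo-3-[(2S)-2,3-dihydroxy-3-methylbutyl]-6-hydroxybenzaldehyde F1. A Suzuki–Miyaura coupling of F1 with trifluoroborate 14 (Pd(OAc)2, SPhos, K2CO3, toluene/H2O, 80 °C) gives 18 with retention of the E geometry.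

2. Step 7 (cross-metathesis with hept-1-ene in the presence of the alkenylboronate). The E/Z ratio of the new alkene may be modest and the boronate may be eroded by secondary metathesis. The fallback sets out from 9 and comes back at 13, which is then converted into 14 with KHF2 as in step 7. It reverses the order of bond formation, so that no boronate is present when the heptenyl group is installed and the boron is introduced last; it therefore replaces step 6 as well. 9 (3 equiv) and 12 are cross-metathesised to (4S,5S)-4-ethenyl-5-[(1E)-hept-1-en-1-yl]-2,2-dimethyl-1,3-dioxolane F2, the minor Z isomer is removed on AgNO3-impregnated silica, and F2 is then cross-metathesised with 10 to give 13.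

3. Step 4 (formylation of the unprotected triol). The free 1,2-diol may sequester magnesium or react with formaldehyde. The fallback sets out from 4 and comes back at 6 and masks the diol first. 4 is converted with 2,2-dimethoxypropane and pyridinium p-toluenesulfonate in acetone into 4-{[(4S)-2,2,5,5-tetramethyl-1,3-dioxolan-4-yl]methyl}phenol F3. This is formylated under the same MgCl2/Et3N/(CH2O)n conditions to 2-hydroxy-5-{[(4S)-2,2,5,5-tetramethyl-1,3-dioxolan-4-yl]methyl}benzaldehyde F4, and the acetonide is hydrolysed (AcOH/H2O, 50 °C) to give 6.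

Further compounds
F1 | step 8 | 2-bromo-3-[(2S)-2,3-dihydroxy-3-methylbutyl]-6-hydroxybenzaldehyde | O=Cc1c(O)ccc(C[C@H](O)C(C)(C)O)c1Br
F2 | step 7 | (4S,5S)-4-ethenyl-5-[(1E)-hept-1-en-1-yl]-2,2-dimethyl-1,3-dioxolane | CCCCC/C=C/[C@@H]1OC(C)(C)O[C@H]1C=C
F3 | step 4 | 4-{[(4S)-2,2,5,5-tetramethyl-1,3-dioxolan-4-yl]methyl}phenol | CC1(C)O[C@@H](Cc2ccc(O)cc2)C(C)(C)O1
F4 | step 4 | 2-hydroxy-5-{[(4S)-2,2,5,5-tetramethyl-1,3-dioxolan-4-yl]methyl}benzaldehyde | CC1(C)O[C@@H](Cc2ccc(O)c(C=O)c2)C(C)(C)O1
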